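## The problem

The target is a heptacyclic stilbenoid built from two resveratrol units and one oxyresveratrol unit. Its centre is a fully substituted benzene, ring A, with oxygen on A1 and A3, hydrogen on A2 and carbon on A4, A5 and A6. Ring A is fused at A1/A6 and at A3/A4 to two trans-2-(4-hydroxyphenyl)-3-aryl-2,3-dihydrobenzofurans (dihydrofuran 1: O–C-a–C-b; dihydrofuran 2: O–C-e–C-d). Through A4 and A5 it is fused to a seven-membered ring that also holds C-d, two carbons of the resorcinol ring B, the methine C-c (bearing the 2,4-dihydroxyphenyl group) and one CH2.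

All five stereocentres are R. C-a/C-b and C-e/C-d are two identical trans pairs, so the benzodifuran core has a twofold axis through A2 and A5 until the seven-membered ring is closed. C-c is the only centre that must be set relative to the others, and C-d, which sits 1,4 to it across ring B, is the element that can control it.

Three contiguous carbon substituents on A4–A6, two of them diarylmethines, make stepwise substitution of a bought resorcinol unattractive. The eight phenols (oxidation, quinone methides) and the two 4-oxybenzylic C–O bonds of the dihydrofurans (ionized by acids and Lewis acids, trans being the stable form) will not survive rough treatment.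

The enabling feature is the O, H, O pattern on A1–A3 flanked by two O–CH–CH chains that return to A6 and A4. Ring A can therefore come from three alkynes: a 1,3-diyne carrying the oxygen of dihydrofuran 2 on its terminus, an alkyne held to it by the O–C-e–C-d chain, and an aryne that is captured by the carbinol oxygen of the other chain.

## Retrosynthesis

**25 ⇒ 24.** The eight phenols of 25 are carried as methyl ethers, so only O–CH3 bonds are cut. Methyl ethers tolerate the organometallic, strongly basic and thermal steps before this point, and one operation removes them all. The forward step must cleave them without ionizing the benzylic C–O bonds of the dihydrofurans.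

**24 ⇒ 22.** The bond between C-c and ring B is cut. This removes the seven-membered ring and the only stereocentre outside the dihydrofurans. The precursor 22 is a C2-symmetric benzodifuran with an (E)-2,4-dimethoxystyryl group on A5, so the two 3,5-dimethoxyphenyl rings are equivalent and the ring closure has no regiochemical choice. The side chain is carried as an alkene, not as a protected carbinol: protonation gives the same benzylic cation, no arbitrary extra stereocentre travels through the route, no deprotection is needed, and the alkyne that bears it earlier becomes a conjugated enyne. The forward reaction must deliver one face of the cation to ring B under control of C-d.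

**22 ⇒ 20 (key disconnection).** Three bonds are cut: A3–A4, A5–A6 and O–A1. This opens ring A and both dihydrofurans and leaves the acyclic triyne 20, in which the four stereocentres sit on two open chains. The alternative, building the three contiguous hindered substituents on a preformed arene, would need two separate stereocontrolled annulations at crowded positions. The forward reaction asks that cycloaromatization of the alkoxydiyne with the enyne be faster than thermal decay of the alkynyl ether, and that the carbinol oxygen capture the aryne at A1.

**20 ⇒ 19 + 9.** The sp–sp bond in the middle of the diyne is cut, giving terminal alkynyl ether 19 and bromoalkyne 9. Cutting the O–C(sp) bond instead would require alkoxide substitution at a haloalkyne, which is not a dependable reaction. Both halves come from the same alcohol 8, which is what the twofold symmetry of 22 suggests.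

**19 ⇒ 16 ⇒ 12 + 13.** The two carbons of the alkynyl ether (later A2 and A3) come from trichloroethylene 13 through dichlorovinyl ether 16. Only the O–H bond of alcohol 12 is used, so C-e keeps its configuration.

**12 ⇒ 8 + 11; 9 ⇒ 8; 11 ⇒ 10.** The enyne of 12 is cut at the sp–sp2 bond into terminal alkyne 8 and bromoalkene 11, which comes from cinnamic acid 10 by loss of CO2. Bromoalkyne 9 is 8 with its terminal hydrogen exchanged for bromine.

**8 ⇒ 7 ⇒ 4 + 5.** The C-a–C-b bond is cut. An anti-selective addition of a chiral allenylmetal, made from propargylic mesylate 4, to aldehyde 5 sets both centres in one step. An aldol route would be longer and would pass through an epimerizable α-aryl aldehyde on the way to the alkyne. The forward reaction must transfer the configuration of 4 faithfully and favour the anti isomer.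

**4 ⇒ 3 ⇒ 1 + 2.** The propargylic carbinol is cut into aldehyde 1 and silylacetylene 2. An aldehyde is chosen as the source of the 3,5-dimethoxyphenyl carbon because its carbinol stereocentre is what the chirality transfer needs, and catalytic asymmetric alkynylation supplies it in one step.

## Roads not taken

**Alternative 1: aryne insertion into an indanone.** The cut is at the two bonds from ring B to the seven-membered ring (ring B–C-d and ring B–C-c). In the forward step, fluoride releases aryne A2, the enolate of keto ester A1 adds to it, and the aryl anion attacks the ketone. Fragmentation expands the five-membered ring to the dibenzocycloheptenone A3.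

- Merits: the seven-membered ring and both ring B bonds form in one operation of a well-established type, and the methoxy group next to the aryne directs the regiochemistry.
- Weak points: A3 carries none of the five stereocentres and is racemic. The ketone and the ester must each be turned into an aryl-bearing methine with stereocontrol, and both dihydrofurans still have to be annulated onto ring A, one of them at the position flanked by the seven-membered ring.
- Comparison: the key step of this road is better precedented than that of the chosen plan, and this is conceded. The chosen plan sets against it that four stereocentres are fixed on open chains by one asymmetric sequence used twice, and that ring A and both heterocycles appear in one step, leaving two steps to the target.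

**Alternative 2: ring B by benzannulation on a cycloheptene.** The cut removes four bonds of ring B. In the forward step, light induces Wolff rearrangement of diazo ketone A4. Addition to siloxyalkyne A5, four-electron ring opening and six-electron ring closure give the monosilylated resorcinol A6.

- Merits: the benzannulation is a known, regiodefined route to resorcinols. C-c, C-d and C-e are already in place, so C-c does not depend on a late cation closure; in that respect this road is the safer one.
- Weak points: A4 is a cycloheptene-fused dihydrobenzofuran with three stereocentres and is itself a long synthesis. The photolysis is run beside benzylic ethers. After A6, dihydrofuran 1 with two more stereocentres must still be built onto ring A at an unactivated, flanked C–H position.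
- Comparison: the chosen plan offsets its less certain control of C-c by convergence and by forming the crowded ring A last rather than carrying it.

**Alternative 3: oxidative ring contraction of a flavanone.** The cut is at the bond from ring A to C3 of one dihydrofuran. In the forward step, PhI(OAc)2 with HC(OMe)3 and H2SO4 activates C3 of flavanone A7, and ring A shifts from the carbonyl carbon to C3, giving the trans ester A8.

- Merits: the reaction type is known, enantioenriched flavanones are accessible, the trans relationship is set, and the ester and the ring methyl are handles for ring B and the CH2 group. In certainty of the key step and of its stereochemical transfer this road is superior.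
- Weak points: A8 holds one of the two dihydrofurans and two of the five stereocentres. The ester must be converted into an entire aryl ring at a diarylmethine, the methyl must be functionalized, and the second dihydrofuran and the seven-membered ring remain. The sequence is long and linear, and the strongly acidic oxidant meets electron-rich arenes.
- Comparison: the chosen plan sets against it a key step that solves ring A, both dihydrofurans and the whole substitution pattern at once.

Key step: step 11

Assumption: (R,R)-ProPhenol is taken to give the (S)-alcohol 3; if the sense of induction is the opposite, (S,S)-ProPhenol is used and nothing else changes.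

## Route

Step 1
Reactants: 1 3,5-dimethoxybenzaldehyde; 2 ethynyltrimethylsilane
Product: 3 (S)-1-(3,5-dimethoxyphenyl)-3-(trimethylsilyl)prop-2-yn-1-ol
Conditions: (R,R)-ProPhenol (10 mol %), Me2Zn (3 equiv), Ph3PO (20 mol %), toluene, 0 °C to rt; aq. NH4Cl
Reagents that add atoms: none
Why: Catalytic enantioselective alkynylzinc addition to an aryl aldehyde under a dinuclear zinc–ProPhenol catalyst; the ligand selects the aldehyde face and so sets the carbinol centre.

Step 2
Reactants: 3 (S)-1-(3,5-dimethoxyphenyl)-3-(trimethylsilyl)prop-2-yn-1-ol
Product: 4 (S)-1-(3,5-dimethoxyphenyl)-3-(trimethylsilyl)prop-2-yn-1-yl methanesulfonate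
Conditions: MsCl, Et3N, CH2Cl2, −78 °C; used crude
Reagents that add atoms: methanesulfonyl chloride, CS(=O)(=O)Cl
Why: O-sulfonylation of a secondary propargylic alcohol; only the O–H bond reacts, so configuration is retained. The meta-methoxy groups do not stabilize a benzylic cation, so the mesylate should last long enough to be used directly.

Step 3
Reactants: 4 (S)-1-(3,5-dimethoxyphenyl)-3-(trimethylsilyl)prop-2-yn-1-yl methanesulfonate; 5 4-methoxybenzaldehyde
Product: 7 (1R,2R)-2-(3,5-dimethoxyphenyl)-1-(4-methoxyphenyl)-4-(trimethylsilyl)but-3-yn-1-ol (anti), via allenylindium iodide mesylate 6 (not isolated)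
Conditions: Pd(dppf)Cl2 (5 mol %), InI (1.5 equiv), THF–HMPA (3:1), 0 °C to rt
Reagents that add atoms: none
Why: Palladium-catalysed, indium-mediated propargylation: zerovalent palladium opens 4 in an anti SN2′ sense, transmetalation with retention gives 6, and 6 adds to the aldehyde through a closed SE2′ transition state. The net inversion at the propargylic carbon sets C2, and the chair-like transition state with the aldehyde aryl group turned away from the allene substituent should give the anti carbinol at C1.

Step 4
Reactants: 7 (1R,2R)-2-(3,5-dimethoxyphenyl)-1-(4-methoxyphenyl)-4-(trimethylsilyl)but-3-yn-1-ol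
Product: 8 (1R,2S)-2-(3,5-dimethoxyphenyl)-1-(4-methoxyphenyl)but-3-yn-1-ol
Conditions: K2CO3 (0.2 equiv), MeOH, 0 °C to rt
Reagents that add atoms: none
Why: Methanolysis of the alkynyl–silicon bond with catalytic carbonate; short, cold treatment should avoid propargyl–allenyl isomerization at the benzylic centre (the descriptor at C2 changes only because the priorities change).

Step 5
Reactants: 8 (1R,2S)-2-(3,5-dimethoxyphenyl)-1-(4-methoxyphenyl)but-3-yn-1-ol
Product: 9 (1R,2R)-4-bromo-2-(3,5-dimethoxyphenyl)-1-(4-methoxyphenyl)but-3-yn-1-ol
Conditions: NBS (1.05 equiv), AgNO3 (10 mol %), acetone, 0 °C, dark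
Reagents that add atoms: N-bromosuccinimide, O=C1CCC(=O)N1Br
Why: Silver-catalysed bromination of a terminal alkyne through the silver acetylide; with one equivalent of NBS at 0 °C this should be much faster than bromination of the methoxyarenes, and the free hydroxyl is tolerated.

Step 6
Reactants: 10 (E)-3-(2,4-dimethoxyphenyl)prop-2-enoic acid
Product: 11 (E)-1-(2-bromoethenyl)-2,4-dimethoxybenzene
Conditions: NBS (1.05 equiv), LiOAc (0.2 equiv), MeCN–H2O (97:3), rt
Reagents that add atoms: N-bromosuccinimide, O=C1CCC(=O)N1Br
Why: Catalytic Hunsdiecker-type bromodecarboxylation: the electron-rich cinnamate is brominated at the α-carbon and loses CO2, which gives the (E)-bromoalkene.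

Step 7
Reactants: 8 (1R,2S)-2-(3,5-dimethoxyphenyl)-1-(4-methoxyphenyl)but-3-yn-1-ol; 11 (E)-1-(2-bromoethenyl)-2,4-dimethoxybenzene
Product: 12 (1R,2R,5E)-2-(3,5-dimethoxyphenyl)-6-(2,4-dimethoxyphenyl)-1-(4-methoxyphenyl)hex-5-en-3-yn-1-ol
Conditions: Pd(PPh3)4 (5 mol %), CuI (10 mol %), i-Pr2NH, THF, rt, degassed
Reagents that add atoms: none
Why: Sonogashira coupling of a terminal alkyne with an alkenyl bromide, with retention of alkene geometry; the free alcohol and the propargylic stereocentre are not touched under amine base at room temperature.

Step 8
Reactants: 12 (1R,2R,5E)-2-(3,5-dimethoxyphenyl)-6-(2,4-dimethoxyphenyl)-1-(4-methoxyphenyl)hex-5-en-3-yn-1-ol; 13 trichloroethylene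
Product: 16 (E)-1,2-dichloroethenyl ether of alcohol 12 (oxygen on C1 of the hexenynyl chain), via potassium alkoxide 14 (not isolated), via dichloroacetylene 15 (not isolated)
Conditions: KH (1.05 equiv), THF, 0 °C, 15 min; then Cl2C=CHCl (1.2 equiv), −40 °C to rt
Reagents that add atoms: none
Why: Known alkoxide route to 1,2-dichlorovinyl ethers: the alkoxide eliminates HCl from trichloroethylene and adds trans to the dichloroacetylene so formed. Only the O–H bond of 12 is broken, so the carbinol configuration is kept; no excess base and low temperature guard the propargylic centre.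

Step 9
Reactants: 16 (E)-1,2-dichloroethenyl ether of alcohol 12
Product: 19 ethynyl ether of alcohol 12, (1R,2R,5E)-1-(ethynyloxy)-2-(3,5-dimethoxyphenyl)-6-(2,4-dimethoxyphenyl)-1-(4-methoxyphenyl)hex-5-en-3-yne, via chloroethynyl ether 17 (not isolated), via lithium alkoxyacetylide 18 (not isolated)
Conditions: n-BuLi (2.3 equiv), THF, −78 °C; MeOH, −78 °C; cold NaHCO3 work-up, filtration through base-washed silica at 0 °C, used at once
Reagents that add atoms: none
Why: Elimination of HCl by n-BuLi and lithium–chlorine exchange give the lithium alkoxyacetylide, which is protonated cold; both stereocentres are remote from the reacting carbons. The product is kept cold because benzylic alkynyl ethers rearrange on warming.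

Step 10
Reactants: 19 ethynyl ether of alcohol 12; 9 (1R,2R)-4-bromo-2-(3,5-dimethoxyphenyl)-1-(4-methoxyphenyl)but-3-yn-1-ol
Product: 20 triyne (1R,2R)-2-(3,5-dimethoxyphenyl)-6-{[(1R,2R,5E)-2-(3,5-dimethoxyphenyl)-6-(2,4-dimethoxyphenyl)-1-(4-methoxyphenyl)hex-5-en-3-yn-1-yl]oxy}-1-(4-methoxyphenyl)hexa-3,5-diyn-1-ol
Conditions: CuCl (5 mol %), NH2OH·HCl (0.3 equiv), n-BuNH2 (30% in H2O), Et2O, 0 °C; cold work-up, used at once
Reagents that add atoms: none
Why: Cadiot–Chodkiewicz coupling: the copper acetylide of the terminal alkynyl ether attacks the bromoalkyne and joins two different alkynes selectively. The medium is basic, which alkynyl ethers tolerate, and the free carbinol needs no protection.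

Step 11
Reactants: 20 triyne
Product: 22 (2R,3R,5R,6R)-3,5-bis(3,5-dimethoxyphenyl)-4-[(E)-2-(2,4-dimethoxyphenyl)ethenyl]-2,6-bis(4-methoxyphenyl)-2,3,5,6-tetrahydrobenzo[1,2-b:5,4-b']difuran, via ring A benzyne 21 (not isolated)
Conditions: slow addition of fresh 20 to PhCl (final 0.005 M), K2CO3 (solid), 80 °C, dark, argon
Reagents that add atoms: none
Why: Proposed new method: heating should bring the alkoxy-1,3-diyne (four carbons) and the triple bond of the enyne (two carbons) together in a hexadehydro-Diels–Alder reaction, most likely stepwise through a diradical: the A3–A4 bond forms first and closes dihydrofuran 2 as the tether ring, then the A5–A6 bond closes ring A as benzyne 21. The carbinol oxygen then adds to aryne carbon A1 (five-membered ring, exo attack of a tethered nucleophile) and its proton ends on A2, which closes dihydrofuran 1. The closest known reactions are thermal cycloisomerizations of ether-, ester-, sulfonamide- and ynamide-tethered triynes with capture of the benzyne by a hydroxyl or silyl ether two carbons from the diyne; a diyne that carries an ether oxygen directly on its terminus has not been used. No stereocentre is formed or touched, since the four sp3 centres lie outside the reacting π systems. The ring fusion is fixed by the three-atom tether, and the site of O-attack is fixed by ring size and reinforced by the polarization of a 3-alkoxyaryne, which directs nucleophiles to the carbon meta to oxygen (A1). The selectivity the step needs is one of rate: cycloaromatization has to outrun the [3,3] shift and the retro-ene cleavage that are open to a benzylic alkynyl ether. The conjugated enyne (a radical-stabilizing diynophile, as in tetraynes), the trans-diaryl-substituted tether, high dilution and the lowest workable temperature are chosen for that reason.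

Step 12
Reactants: 22 styryl benzodifuran
Product: 24 octa-O-methyl ether of the target (all five stereocentres R), via benzylic cation 23 (not isolated)
Conditions: TFA (5 equiv), CH2Cl2 (0.005 M), −20 to 0 °C
Reagents that add atoms: none
Why: Acid protonates the 2,4-dimethoxystyrene at the carbon next to ring A, and the benzylic cation alkylates the ortho position of a 3,5-dimethoxyphenyl ring (intramolecular Friedel–Crafts alkylation, seven-membered ring); the two such rings are equivalent by the twofold symmetry of 22. C-c should be set under control of C-d, with the aryl group on the cation turned outward and opposite to the dihydrofuran carbon on C-d; because ionization is reversible in acid, the more stable epimer should accumulate.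

Step 13
Reactants: 24 octa-O-methyl ether of the target
Product: 25 target, CNP0154047.1
Conditions: BBr3 (24 equiv), CH2Cl2, −78 to 0 °C; MeOH, then H2O
Reagents that add atoms: none
Why: Lewis acid cleavage of aryl methyl ethers by BBr3 (bromide attacks the methyl group); aryl–oxygen bonds and the five stereocentres are not involved. Low temperature is meant to spare the benzylic C–O bonds of the dihydrofurans, for which trans is in any case the stable arrangement.

## Compound list

1 | 3,5-dimethoxybenzaldehyde | COc1cc(C=O)cc(OC)c1 | starting material
2 | ethynyltrimethylsilane | C#C[Si](C)(C)C | starting material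
3 | (S)-1-(3,5-dimethoxyphenyl)-3-(trimethylsilyl)prop-2-yn-1-ol | C[Si](C)(C)C#C[C@@H](O)c1cc(OC)cc(OC)c1 | intermediate
4 | (S)-1-(3,5-dimethoxyphenyl)-3-(trimethylsilyl)prop-2-yn-1-yl methanesulfonate | C[Si](C)(C)C#C[C@@H](OS(C)(=O)=O)c1cc(OC)cc(OC)c1 | intermediate
5 | 4-methoxybenzaldehyde | COc1ccc(C=O)cc1 | starting material
6 | iodo(methanesulfonato)[3-(3,5-dimethoxyphenyl)-1-(trimethylsilyl)propa-1,2-dienyl]indium, axis from anti SN2′ opening of 4 | COc1cc(OC)cc(c1)C([H])=[C@]=C([Si](C)(C)C)[In](I)OS(C)(=O)=O | intermediate (not isolated)
7 | (1R,2R)-2-(3,5-dimethoxyphenyl)-1-(4-methoxyphenyl)-4-(trimethylsilyl)but-3-yn-1-ol | O[C@@H](c1ccc(OC)cc1)[C@H](c1cc(OC)cc(OC)c1)C#C[Si](C)(C)C | intermediate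
8 | (1R,2S)-2-(3,5-dimethoxyphenyl)-1-(4-methoxyphenyl)but-3-yn-1-ol | O[C@@H](c1ccc(OC)cc1)[C@H](c1cc(OC)cc(OC)c1)C#C | intermediate
9 | (1R,2R)-4-bromo-2-(3,5-dimethoxyphenyl)-1-(4-methoxyphenyl)but-3-yn-1-ol | O[C@@H](c1ccc(OC)cc1)[C@H](c1cc(OC)cc(OC)c1)C#CBr | intermediate
10 | (E)-3-(2,4-dimethoxyphenyl)prop-2-enoic acid | COc1ccc(/C=C/C(O)=O)c(OC)c1 | starting material
11 | (E)-1-(2-bromoethenyl)-2,4-dimethoxybenzene | COc1ccc(/C=C/Br)c(OC)c1 | intermediate
12 | (1R,2R,5E)-2-(3,5-dimethoxyphenyl)-6-(2,4-dimethoxyphenyl)-1-(4-methoxyphenyl)hex-5-en-3-yn-1-ol | O[C@@H](c1ccc(OC)cc1)[C@H](c1cc(OC)cc(OC)c1)C#C/C=C/c1ccc(OC)cc1OC | intermediate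
13 | trichloroethylene | ClC=C(Cl)Cl | starting material
14 | potassium alkoxide of 12 | [K+].[O-][C@@H](c1ccc(OC)cc1)[C@H](c1cc(OC)cc(OC)c1)C#C/C=C/c1ccc(OC)cc1OC | intermediate (not isolated)
15 | dichloroacetylene | ClC#CCl | intermediate (not isolated)
16 | (E)-1,2-dichloroethenyl ether of 12 | Cl/C=C(/Cl)O[C@@H](c1ccc(OC)cc1)[C@H](c1cc(OC)cc(OC)c1)C#C/C=C/c1ccc(OC)cc1OC | intermediate
17 | chloroethynyl ether of 12 | ClC#CO[C@@H](c1ccc(OC)cc1)[C@H](c1cc(OC)cc(OC)c1)C#C/C=C/c1ccc(OC)cc1OC | intermediate (not isolated)
18 | lithium alkoxyacetylide from 16 | [Li]C#CO[C@@H](c1ccc(OC)cc1)[C@H](c1cc(OC)cc(OC)c1)C#C/C=C/c1ccc(OC)cc1OC | intermediate (not isolated)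
19 | ethynyl ether of 12 | C#CO[C@@H](c1ccc(OC)cc1)[C@H](c1cc(OC)cc(OC)c1)C#C/C=C/c1ccc(OC)cc1OC | intermediate
20 | triyne carbinol with alkynyl ether tether | O[C@@H](c1ccc(OC)cc1)[C@H](c1cc(OC)cc(OC)c1)C#CC#CO[C@@H](c1ccc(OC)cc1)[C@H](c1cc(OC)cc(OC)c1)C#C/C=C/c1ccc(OC)cc1OC | intermediate
21 | ring A benzyne fused to dihydrofuran 2, carbinol arm free | O[C@@H](c1ccc(OC)cc1)[C@H](c1cc(OC)cc(OC)c1)C1=C(/C=C/c2ccc(OC)cc2OC)C2=C(C#C1)O[C@@H](c1ccc(OC)cc1)[C@@H]2c1cc(OC)cc(OC)c1 | intermediate (not isolated)
22 | (2R,3R,5R,6R)-3,5-bis(3,5-dimethoxyphenyl)-4-[(E)-2-(2,4-dimethoxyphenyl)ethenyl]-2,6-bis(4-methoxyphenyl)-2,3,5,6-tetrahydrobenzo[1,2-b:5,4-b']difuran | COc1ccc([C@@H]2Oc3cc4c(c(c3[C@H]2c2cc(OC)cc(OC)c2)/C=C/c2ccc(OC)cc2OC)[C@@H](c2cc(OC)cc(OC)c2)[C@H](c2ccc(OC)cc2)O4)cc1 | intermediate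
23 | 2,4-dimethoxybenzylic cation from 22 | COc1ccc([C@@H]2Oc3cc4c(c(c3[C@H]2c2cc(OC)cc(OC)c2)C[CH+]c2ccc(OC)cc2OC)[C@@H](c2cc(OC)cc(OC)c2)[C@H](c2ccc(OC)cc2)O4)cc1 | intermediate (not isolated)
24 | octa-O-methyl ether of the target | COc1ccc([C@@H]2Oc3cc4c5c(c3[C@H]2c2cc(OC)cc(OC)c2)C[C@H](c2ccc(OC)cc2OC)c2c(OC)cc(OC)cc2[C@H]5[C@H](c2ccc(OC)cc2)O4)cc1 | intermediate
25 | CNP0154047.1 | Oc1ccc([C@@H]2Oc3cc4c5c(c3[C@H]2c2cc(O)cc(O)c2)C[C@H](c2ccc(O)cc2O)c2c(O)cc(O)cc2[C@H]5[C@H](c2ccc(O)cc2)O4)cc1 | target

## Step count and least certain steps

Total: 13 steps. Longest linear sequence: 11 steps (1–4, 7–13).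

**Step 11 (key step, proposed new method).**
- What may go wrong: the alkynyl ether oxygen sits on a 4-methoxybenzylic carbon. A [3,3] shift onto the anisyl ring or a retro-ene cleavage to a ketene may consume 20 at or below the temperature the cycloaromatization needs. Once the benzyne is formed, arylation by the neighbouring dimethoxyphenyl ring may compete with O–H capture, and ring closure through the styryl carbon instead of the diyne is also possible.
- Fallback (known reaction types only, longer; it gives up the alkyne-based construction of ring A): it sets out from bromoalkene 11 and comes back at 22.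
  - Ring A is bought as 5-bromoresorcinol. O-Alkylation with 4-methoxybenzyl chloride gives bis(4-methoxybenzyl) ether F1, whose benzylic CH2 groups are the future C-a and C-e.
  - Iodination with NIS at the two positions flanking bromine gives diiodide F2.
  - Carbonylative Suzuki–Miyaura coupling at the two C–I bonds (CO, 3,5-dimethoxyphenylboronic acid, PdCl2(PPh3)2) gives diketone F3.
  - Hydrazine gives bis-hydrazone F4, and MnO2 oxidizes it to bis(diaryldiazomethane) F5.
  - Rh2(PTAD)4, used as the enantiomer that gives 3R, inserts each carbene into the neighbouring ArCH2–O C–H bond. This enantioselective C–H insertion of donor/donor carbenes should give the 2,3-cis bis(dihydrobenzofuran) F6, with C-b and C-d set by the catalyst.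
  - TFA at 0 °C equilibrates C-a and C-e through reversible opening of the 4-methoxybenzylic C–O bonds and should give the all-trans bromide F7.
  - Bromoalkene 11 is converted into pinacol boronate F8 (B2pin2, Pd(dppf)Cl2, KOAc). Suzuki–Miyaura coupling of F7 with F8 (Pd(OAc)2, SPhos, K3PO4) places the styryl group on A5 and gives 22.

**Step 3.**
- What may go wrong: racemization of the aryl-substituted allenylpalladium or allenylindium before addition, leakage to the syn isomer with an aromatic aldehyde, or decomposition of the benzylic mesylate.
- Fallback (purity by resolution, not by chirality transfer): it sets out from 7 and comes back at 8. Crude 7 is esterified with (S)-O-methylmandelic acid (DCC, DMAP) to mandelate F9. The diastereomers, including those from the syn series, are separated by chromatography or crystallization. K2CO3 in MeOH then removes both the ester and the silyl group and gives 8.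

**Step 9 (with step 10).**
- What may go wrong: loss of the terminal benzylic alkynyl ether during isolation (sigmatropic shift, hydration), β-elimination of the lithium alkoxyacetylide on warming, or addition of amine or water during the copper-catalysed coupling.
- Fallback (no free alkynyl ether, no aqueous amine): it sets out from 16 and comes back at 20. After n-BuLi at −78 °C, CuBr·SMe2 converts 18 into copper alkoxyacetylide F10. Bromoalkyne 9 and pyridine are then added at −20 to 0 °C (stoichiometric copper acetylide–bromoalkyne coupling) to give 20.

**Step 12.**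
- What may go wrong: poor facial selectivity at the planar cation (wrong epimer at C-c), acid-induced opening of the dihydrofurans, or intermolecular alkylation.
- Fallback (closure on the free phenol, as in acid-induced cyclizations of unprotected oligostilbenes): it sets out from 22 and comes back at 25. Nucleophilic demethylation with NaSEt in DMF at 130 °C gives octaphenol F11. Dilute HCl in MeOH or formic acid at rt then protonates the resorcinyl styrene and closes the seven-membered ring directly to 25, under conformational control by the hydrogen-bonded free phenols.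

**Step 13.**
- What may go wrong: ionization or bromide opening of the benzylic C–O bonds of the dihydrofurans by the Lewis acid, with epimerization or rearrangement, and incomplete cleavage of eight ethers.
- Fallback (SN2 at methyl under basic conditions, no Lewis acid): it sets out from 24 and comes back at 25 with NaSEt in DMF at 130 °C; no new compound is made.

## Further compounds

F1 | step 11 | 1-bromo-3,5-bis[(4-methoxyphenyl)methoxy]benzene | Brc1cc(OCc2ccc(OC)cc2)cc(OCc2ccc(OC)cc2)c1
F2 | step 11 | 2-bromo-1,3-diiodo-4,6-bis[(4-methoxyphenyl)methoxy]benzene | Brc1c(I)c(OCc2ccc(OC)cc2)cc(OCc2ccc(OC)cc2)c1I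
F3 | step 11 | {2-bromo-4,6-bis[(4-methoxyphenyl)methoxy]-1,3-phenylene}bis[(3,5-dimethoxyphenyl)methanone] | Brc1c(C(=O)c2cc(OC)cc(OC)c2)c(OCc2ccc(OC)cc2)cc(OCc2ccc(OC)cc2)c1C(=O)c1cc(OC)cc(OC)c1
F4 | step 11 | bis-hydrazone of F3 | Brc1c(C(=NN)c2cc(OC)cc(OC)c2)c(OCc2ccc(OC)cc2)cc(OCc2ccc(OC)cc2)c1C(=NN)c1cc(OC)cc(OC)c1
F5 | step 11 | bis(diaryldiazomethane) from F4 | Brc1c(C(=[N+]=[N-])c2cc(OC)cc(OC)c2)c(OCc2ccc(OC)cc2)cc(OCc2ccc(OC)cc2)c1C(=[N+]=[N-])c1cc(OC)cc(OC)c1
F6 | step 11 | (2S,3R,5R,6S)-4-bromo-3,5-bis(3,5-dimethoxyphenyl)-2,6-bis(4-methoxyphenyl)-2,3,5,6-tetrahydrobenzo[1,2-b:5,4-b']difuran (2,3-cis and 5,6-cis) | COc1ccc([C@H]2Oc3cc4c(c(Br)c3[C@H]2c2cc(OC)cc(OC)c2)[C@@H](c2cc(OC)cc(OC)c2)[C@@H](c2ccc(OC)cc2)O4)cc1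
F7 | step 11 | (2R,3R,5R,6R)-4-bromo-3,5-bis(3,5-dimethoxyphenyl)-2,6-bis(4-methoxyphenyl)-2,3,5,6-tetrahydrobenzo[1,2-b:5,4-b']difuran (all trans) | COc1ccc([C@@H]2Oc3cc4c(c(Br)c3[C@H]2c2cc(OC)cc(OC)c2)[C@@H](c2cc(OC)cc(OC)c2)[C@H](c2ccc(OC)cc2)O4)cc1
F8 | step 11 | (E)-2-[2-(2,4-dimethoxyphenyl)ethenyl]-4,4,5,5-tetramethyl-1,3,2-dioxaborolane | COc1ccc(/C=C/B2OC(C)(C)C(C)(C)O2)c(OC)c1
F9 | step 3 | (S)-O-methylmandelate ester of 7 | CO[C@H](C(=O)O[C@@H](c1ccc(OC)cc1)[C@H](c1cc(OC)cc(OC)c1)C#C[Si](C)(C)C)c1ccccc1
F10 | step 9 | copper alkoxyacetylide from 18 (monovalent copper) | [Cu]C#CO[C@@H](c1ccc(OC)cc1)[C@H](c1cc(OC)cc(OC)c1)C#C/C=C/c1ccc(OC)cc1OC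
F11 | step 12 | octaphenol corresponding to 22 | Oc1ccc([C@@H]2Oc3cc4c(c(c3[C@H]2c2cc(O)cc(O)c2)/C=C/c2ccc(O)cc2O)[C@@H](c2cc(O)cc(O)c2)[C@H](c2ccc(O)cc2)O4)cc1
F0 | step 13 | none | none
A1 | alternative 1 | methyl 4,6-bis(benzyloxy)-2-oxo-2,3-dihydro-1H-indene-1-carboxylate | COC(=O)C1C(=O)Cc2cc(OCc3ccccc3)cc(OCc3ccccc3)c21
A2 | alternative 1 | 3,5-dimethoxybenzyne | COC1=CC(OC)=CC#C1
A3 | alternative 1 | methyl bis(benzyloxy)-dimethoxy-oxo-dibenzo[a,d]cycloheptene carboxylate (ketone at C7, ester at C8) | COC(=O)C1c2cc(OC)cc(OC)c2C(=O)Cc2cc(OCc3ccccc3)cc(OCc3ccccc3)c21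
A4 | alternative 2 | cycloheptenyl diazomethyl ketone fused to the ring A dihydrobenzofuran | C(Oc1cc2c3c(c1)C[C@H](c1ccc(OC)cc1OC)C=C(C(=O)C=[N+]=[N-])[C@H]3[C@H](c1ccc(OC)cc1)O2)c1ccccc1
A5 | alternative 2 | triisopropylsiloxyethyne | C#CO[Si](C(C)C)(C(C)C)C(C)C
A6 | alternative 2 | ring B phenol silyl ether of the dibenzocycloheptane–dihydrobenzofuran core | C(Oc1cc2c3c(c1)C[C@H](c1ccc(OC)cc1OC)c1c(O)cc(O[Si](C(C)C)(C(C)C)C(C)C)cc1[C@H]3[C@H](c1ccc(OC)cc1)O2)c1ccccc1
A7 | alternative 3 | (2R)-7-(benzyloxy)-2-(4-methoxyphenyl)-5-methylchroman-4-one | O=C1C[C@H](c2ccc(OC)cc2)Oc2cc(OCc3ccccc3)cc(C)c21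
A8 | alternative 3 | methyl (2R,3R)-6-(benzyloxy)-2-(4-methoxyphenyl)-4-methyl-2,3-dihydrobenzofuran-3-carboxylate | COC(=O)[C@H]1[C@H](c2ccc(OC)cc2)Oc2cc(OCc3ccccc3)cc(C)c21
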